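## Analysis of the target

The target (C26H34O7) is a tetracyclic methyl ester. Ring A is a δ-lactone whose alkyl oxygen sits on a CMe2 group. Ring A shares two sp2 carbons with ring B, a cyclohepta-1,3-diene, numbered here: 1 ring-fusion CH, 2 C(CH3)=, 3 =C carrying the lactone CH2, 4 C carrying the CMe2O group, 5 =CH, 6 CH2, 7 angular quaternary carbon with a methyl group. Ring B is trans-fused through positions 1 and 7 to the cyclohexane ring C. Ring C shares three atoms with the ketol ring D, so C and D form a bicyclo[3.3.1]nonane: the bridgehead next to the angular carbon carries CO2CH3, the other bridgehead carries CH3, the one-carbon bridge is a spiro-epoxide, and the three-carbon bridge of ring D reads CH2–C(CH3)(OH)–C(=O).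

There are six stereocentres. The angular methyl and the ring-fusion hydrogen are anti. The two bridgeheads are tied together by the bicycle. The ring D hydroxyl is exo (convex face) and its geminal methyl endo. The epoxide oxygen lies over ring D on the side of that hydroxyl, and the epoxide CH2 points toward ring C and the angular methyl. Angular carbon, ester bridgehead, epoxide carbon and methyl bridgehead are four contiguous fully substituted carbons, with the tertiary carbinol close by.

The sensitive groups are the epoxide (acid, neighbouring hydroxyl), the tertiary α-ketol (acyloin shift, retro-aldol), the tertiary allylic C–O bond of the lactone (ionisation) and the diene (double-bond migration under acid). The ester on its neopentyl bridgehead is robust. The difficulties are the crowded bridged core, a seven-membered diene with defined alkene positions, and the need to bring in the acid-labile functions last.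

The strategy rests on ring D. Its three-carbon bridge (methylene, methyl carbinol, ketone) spans the ester bridgehead and the methyl bridgehead, the two carbons flanking the one-carbon bridge. That is the carbon chain of methacrolein laid across the two α-carbons of a cyclohexanone (ring C with the bridge carbon as carbonyl), and the ester makes that ketone a β-keto ester.

## Retrosynthetic reasoning

**24 ⇒ 23.** The two C–O bonds of the epoxide are cut first. The epoxide is the most acid-sensitive group and the tertiary hydroxyl of 23 can steer the oxygen onto the correct face of the exocyclic methylene. The forward step must oxidise this one alkene and leave the electron-rich diene alone.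

**23 ⇒ 22.** The lactone C–O bond (carbinol oxygen to CMe2) and the diene are traced back to a tertiary allylic alcohol with a tert-butyl ester arm and an intact isopropenyl group. The cut is made at the alkyl C–O bond because an isopropenyl group is what the terpene starting material supplies. The forward step must lose water to the 2,3/4,5-diene and add the carboxyl group across the isopropenyl alkene.

**22 ⇒ 21 ⇒ 20.** The methyl group at ring B position 2 is cut from a ketone, and the acetate arm at position 3 from an alkenyl bromide. Both come from one functional array, the 2-bromo enone 20. This turns two C–C bond formations into a carbonyl addition and a cross-coupling at positions differentiated by their functional groups.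

**20 ⇒ 18 ⇒ 17.** Position 3 of ring B is removed altogether, cutting both of its ring bonds. This leaves the six-membered ketone 17 with the isopropenyl group on its α-carbon, a pattern available from a monoterpene. The forward reaction is a one-carbon ring expansion of the silyl dienol ether 18 that must insert the carbon on the isopropenyl side and leave a handle on it.

**17 ⇒ 16 ⇒ 15 ⇒ 14 ⇒ 13.** On ring D the hydroxyl is cut from the carbon next to the ketone (enolate oxidation, exo attack), the ketone is traced to a secondary alcohol, and the exocyclic methylene to the bridge ketone. The terpene ketone is carried as a dioxolane through these steps so that methylenation and enolisation can only occur in the bicycle. This arrives at 13, a bicyclo[3.3.1]nonan-9-one aldol.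

**13 ⇒ 10 + 11 (key disconnection).** Both bonds from the three-carbon bridge to the bridgeheads are cut: ester bridgehead–CH2 and methyl bridgehead–CHOH. The cut is made in ring D and not in ring C because the excised fragment is then exactly the enal 11. Both bonds end at α-carbons of one ketone, so a conjugate addition followed by an aldol reaction can form them in one flask. What remains is the trans-decalin β-keto ester 10. The forward reaction must deliver the chain axially, anti to the angular methyl, and then close onto the only remaining α-carbon.

**10 ⇒ 9 ⇒ 8.** The dioxolane is removed and the ring-fusion carbon is inverted, which leads back to the cis-fused silyl enol ether 8. The ring-fusion carbon lies next to a ketone, so the stable trans fusion should be reachable by equilibration, but the α-isopropenyl group makes this a delicate step (see the uncertain steps).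

**8 ⇒ 2 + 7.** Ring C is cut at the bonds ester carbon–angular carbon and ring CH2–ring-fusion carbon, a Diels–Alder retron. Enone 2 supplies the angular methyl, the isopropenyl group and the absolute configuration. Diene 7 supplies the β-keto ester with its ring methyl.

**2 ⇒ 1; 7 ⇒ 6 ⇒ 3 + 4.** Enone 2 is the allylic oxidation product of 1. Diene 7 is the silyl enol ether of β-keto ester 6, made by acylation of 3 with 4.

## Alternatives that were turned down

**Alternative 1:** ring-closing metathesis to form ring B on the finished bicycle.
- Disconnection: the ring B alkene between positions 4 and 5.
- Forward key step: the second-generation Grubbs catalyst would join the allyl group on the angular carbon of diene A1 to the methylene of its 2-substituted vinyl ketone, expel ethylene and give cycloheptenone A2.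
- For: the lactone carbinol oxygen is already present as a silyl ether, so ring A could be closed by acylation instead of by acid-mediated addition to an alkene. No carbene and no ring expansion are needed.
- Against: the alkene to be formed is trisubstituted, electron-poor and attached to a fully substituted carbon, one of the hardest metathesis classes. The exocyclic methylene on the bridge is a second 1,1-disubstituted alkene. A1 needs three contiguous stereocentres on ring C, one of them a side-chain CH(CH3) that is later destroyed, and no terpene ring supplies the configuration. After closure, the position 3 ketone must still become the tetrasubstituted alkene with the acetate arm, and an aldol–dehydration there would prefer the exocyclic conjugated position.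
- Comparison: it is stronger than the chosen plan on the lactone oxygen and on avoiding acid at the end. It is weaker in step economy and in the source of stereochemistry, and it would still need a way to build ring D, which is what the chosen strategy provides in one flask.

**Alternative 2:** the terpene enone Diels–Alder reaction as the central step.
- Disconnection: the two ring C bonds ester carbon–angular carbon and ring CH2–ring-fusion carbon.
- Forward key step: under AlBr3/AlMe3 the silyloxydiene ester 7 adds across the enone double bond of 2 to give the cis-fused adduct A3 (identical with 8).
- For: it is convergent, creates the angular quaternary carbon, transfers the absolute configuration from the chiral pool and brings in every carbon of ring C together with the latent β-keto ester. On convergence and stereochemical economy it is at least as strong as the chosen key step, and the chosen route uses it to reach its precursor.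
- Against, as the centre of the plan: the dienophile is β,β-disubstituted, the ring fusion comes out cis and must be corrected, and facial control rests on a substituent on the far side of the carbonyl group. It does not address the bridged ring D with its two quaternary bridgeheads.
- Comparison: the chosen strategy is complementary. It builds a ring, two bonds and four stereocentres where the cycloaddition leaves a simple β-keto ester.

**Alternative 3:** dibromocarbene ring expansion as the central step.
- Disconnection: both ring bonds of ring B position 3.
- Forward key step: dibromocarbene (CHBr3, KOt-Bu) adds to the tetrasubstituted silyl enol ether of 18, and the dibromocyclopropane opens with loss of bromide and silyl group to the 2-bromo enone A4 (identical with 20).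
- For: one operation enlarges the ring and delivers a ketone where the methyl group must go and an alkenyl bromide where the acetate arm must go. The position of the enol ether fixes the regiochemistry. On ring size and handle placement it is stronger than the chosen key step, and the chosen route uses it downstream.
- Against, as the centre of the plan: the electrophilic carbene must choose among the silyl enol ether, its conjugated isopropenyl partner and the exocyclic methylene. Strong base meets a silylated ketol. No stereocentre is set. The risk falls late, on an advanced intermediate, and the bicycle must already exist.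
- Comparison: the chosen strategy puts the main risk at step 7, on material made in six steps, and builds the stereochemically dense part of the molecule.

Key step: step 7

Remark on the chemistry: centres that are later destroyed or re-set (carbons α to a carbonyl group, the secondary carbinol of 13, the tertiary carbinol of 22) are drawn as one epimer, and β-keto esters are drawn in the keto form.

## Route

Step 1
Reactants: 1 (S)-(−)-limonene
Product: 2 (R)-isopiperitenone
Conditions: Cr(CO)6 (0.5 equiv), t-BuOOH (3 equiv), MeCN, reflux
Reagents that add atoms: tert-butyl hydroperoxide, CC(C)(C)OO
Why: Chromium-catalysed allylic C–H oxidation with a hydroperoxide, known for limonene; the ring methylene between the trisubstituted alkene and the isopropenyl-bearing carbon gives 2, and the regioisomeric enone from the other allylic methylene is removed by chromatography. The stereocentre is untouched; its descriptor changes from S to R only because the new carbonyl changes the priorities.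

Step 2
Reactants: 3 Meldrum's acid; 4 methacryloyl chloride
Product: 6 methyl 4-methyl-3-oxopent-4-enoate, via acyl Meldrum's acid 5 (not isolated)
Conditions: pyridine (2 equiv), CH2Cl2, 0 °C; then MeOH, reflux
Reagents that add atoms: methanol, CO
Why: C-Acylation of Meldrum's acid by the acid chloride, then methanolysis of the acyl Meldrum's acid with loss of acetone and CO2 (standard β-keto ester synthesis); the α-methyl group makes this vinyl ketone much less prone to polymerise than the unsubstituted parent.

Step 3
Reactants: 6 methyl 4-methyl-3-oxopent-4-enoate
Product: 7 methyl (2Z)-3-[(tert-butyldimethylsilyl)oxy]-4-methylpenta-2,4-dienoate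
Conditions: t-BuMe2SiOTf (1.1 equiv), Et3N (1.5 equiv), CH2Cl2, 0 °C; aq. NaHCO3 work-up
Reagents that add atoms: tert-butyldimethylsilyl triflate, CC(C)(C)[Si](C)(C)OS(=O)(=O)C(F)(F)F
Why: O-Silylation of the enolised β-keto ester with a silyl triflate and an amine gives the 2-silyloxydiene; the Z isomer (ester and silyloxy cis, the geometry of the hydrogen-bonded enol) is expected and is the reactive one, because its ester is on the outside of the s-cis diene.

Step 4
Reactants: 2 (R)-isopiperitenone; 7 silyloxydiene ester
Product: 8 cis-fused Diels–Alder adduct (silyl enol ether)
Conditions: AlBr3 (1.5 equiv), AlMe3 (0.15 equiv), toluene/CH2Cl2, −10 °C → rt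
Reagents that add atoms: none
Why: Diels–Alder reaction of a β,β-disubstituted cyclohexenone with a 2-silyloxydiene under the strongly Lewis-acidic AlBr3/AlMe3 mixture used for hindered partners; the silyl enol ether makes the ester-bearing diene terminus the nucleophilic one, so it bonds to the enone β-carbon and creates the angular quaternary carbon. Suprafacial endo addition to the enone face anti to the isopropenyl group of 2 sets the angular carbon (final configuration) and the ring-fusion carbon (cis, corrected in step 5).

Step 5
Reactants: 8 cis-fused Diels–Alder adduct
Product: 9 trans-fused diketo ester
Conditions: NaOMe (2.5 equiv), MeOH/THF, 0 °C → rt; AcOH quench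
Reagents that add atoms: none
Why: Methoxide cleaves the silyl enol ether to the β-keto ester enolate and, through the enolate of the other ketone, equilibrates the ring-fusion carbon; the trans-decalin is expected to be favoured because its axial angular methyl faces only the two carbonyl carbons across the rings while ester, ring methyl and isopropenyl are all equatorial. The reaction is stopped as soon as epimerisation is complete, because longer exposure would move the isopropenyl double bond into conjugation.

Step 6
Reactants: 9 trans-fused diketo ester
Product: 10 ketal β-keto ester (precursor of the key step)
Conditions: (Me3SiOCH2)2 (1.5 equiv), Me3SiOTf (0.1 equiv), CH2Cl2, −78 → −20 °C; pyridine quench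
Reagents that add atoms: 1,2-bis(trimethylsilyloxy)ethane, C[Si](C)(C)OCCO[Si](C)(C)C
Why: Noyori ketalisation under aprotic conditions; the isolated ketone is the more basic carbonyl, whereas the β-keto ester carbonyl is enolised and electron-poor, so the dioxolane should form at the terpene ketone only. Low temperature and the absence of protic acid keep the α-isopropenyl ketone from isomerising before it is masked.

Step 7
Reactants: 10 ketal β-keto ester; 11 methacrolein
Product: 13 ketal aldol (bicyclo[3.3.1]nonan-9-one), via keto aldehyde 12 (not isolated)
Conditions: DBU (0.1 equiv), CH2Cl2, 0 °C → rt; evaporate; TsOH (anhydrous, 0.3 equiv), CH2Cl2, 0 °C → rt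
Reagents that add atoms: none
Why: DBU generates the stabilised enolate of β-keto ester 10, which adds 1,4 to the unsubstituted β-carbon of methacrolein; protonation gives keto aldehyde 12, whose ester-bearing carbon is now quaternary. Acid then enolises the ring ketone toward its only remaining α-hydrogen, at the methyl-bearing carbon, and the enol attacks the protonated aldehyde to give aldol 13; dehydration cannot follow because the new bridgehead has no hydrogen. The closest known reaction type is the α,α′-annulation of 2-carboalkoxycyclohexanones with acrolein-type enals to bicyclo[3.3.1]nonan-9-ones (Michael addition, then aldol). The one new ring is six-membered and closes in a 6-(enolendo)-exo-trig mode (the enol C=C lies inside the new ring, the aldehyde C=O outside it), which is a favoured closure. The ester-bearing bridgehead is set in the conjugate addition: the enolate of the trans-decalin chair is attacked axially, on the face anti to the axial angular methyl on the neighbouring quaternary carbon, so the three-carbon chain ends up axial. The methyl-bearing bridgehead is not an independent choice, because the axial chain can reach the enol carbon only from its own face, which leaves the bridgehead methyl equatorial. The carbinol carbon and its methyl-bearing neighbour are expected mainly as the diequatorial isomer drawn, and any mixture converges in steps 9 and 10. The step needs C- over O-alkylation and 1,4- over 1,2-addition (soft enolate, amidine base), a single enolisation site (secured by the quaternary ester carbon) and survival of the dioxolane and the isopropenyl group (anhydrous, substoichiometric acid after removal of excess enal).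

Step 8
Reactants: 13 ketal aldol
Product: 14 methylene alcohol
Conditions: Zn/CH2Br2/TiCl4 reagent (pre-formed in THF, 5 °C), CH2Cl2, 0 °C → rt
Reagents that add atoms: dibromomethane, BrCBr
Why: Takai–Lombardo methylenation; the non-basic zinc/titanium methylene reagent adds to hindered ketones that resist Wittig reagents and cannot trigger retro-aldol cleavage as a basic ylide would. Only one ketone is free (the other is the dioxolane), ester and alkene are inert, and the free hydroxyl only consumes reagent.

Step 9
Reactants: 14 methylene alcohol
Product: 15 methylene ketone
Conditions: Dess–Martin periodinane (1.5 equiv), NaHCO3, CH2Cl2, rt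
Reagents that add atoms: none
Why: Dess–Martin oxidation of the hindered secondary alcohol under buffered conditions; the product is a β,γ-unsaturated ketone that cannot move into conjugation because the carbon between carbonyl and alkene is the quaternary bridgehead.

Step 10
Reactants: 15 methylene ketone
Product: 16 ketol (tertiary α-hydroxy ketone)
Conditions: KN(SiMe3)2 (1.3 equiv), THF, −78 °C; then 2-(phenylsulfonyl)-3-phenyloxaziridine (1.5 equiv), −78 °C; aq. NH4Cl
Reagents that add atoms: 2-(phenylsulfonyl)-3-phenyloxaziridine (Davis reagent), O=S(=O)(c1ccccc1)N1OC1c1ccccc1
Why: Enolate hydroxylation with the Davis oxaziridine; the ketone has a single α-hydrogen (its other α-carbon is the bridgehead), so only one enolate can form. The oxaziridine approaches the exo face of ring D, because the endo face is closed by ring C and its axial ring-fusion hydrogen; this places the hydroxyl exo and pushes the methyl endo, as in the target.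

Step 11
Reactants: 16 ketol
Product: 17 diketone (terpene ketone set free)
Conditions: pyridinium p-toluenesulfonate (0.3 equiv), acetone/H2O (10:1), 50 °C
Reagents that add atoms: water, O
Why: Acid-catalysed hydrolysis of the dioxolane, which is strained by a 1,3-diaxial contact with the angular methyl and should open under weak acid; pyridinium tosylate is too weak to protonate the exocyclic methylene or to shift the α-ketol.

Step 12
Reactants: 17 diketone
Product: 18 bis-silyl compound (silyl ether and silyl dienol ether)
Conditions: Me3SiOTf (3 equiv), Et3N (5 equiv), CH2Cl2, 0 °C; aq. NaHCO3 work-up
Reagents that add atoms: trimethylsilyl triflate, C[Si](C)(C)OS(=O)(=O)C(F)(F)F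
Why: Soft enolisation with silyl triflate and amine; only the terpene-ring ketone has α-hydrogens, and enolisation toward the isopropenyl-bearing carbon gives the conjugated 2-silyloxydiene instead of the enol ether at the hindered ring-fusion carbon. The tertiary hydroxyl is silylated at the same time, which protects the ketol from the base of step 13.

Step 13
Reactants: 18 bis-silyl compound
Product: 20 ring-expanded 2-bromo enone, via dibromocyclopropane 19 (not isolated)
Conditions: CHBr3 (1.5 equiv), KOt-Bu (1.4 equiv), pentane, −20 °C → rt; aq. NaHCO3 work-up
Reagents that add atoms: bromoform, BrC(Br)Br
Why: Dibromocarbene is electrophilic and adds to the most electron-rich double bond, the tetrasubstituted silyl enol ether, from the face anti to the angular methyl; the siloxy-dibromocyclopropane 19 then opens with loss of bromide and of the silyl group to the ring-enlarged 2-bromo enone (known one-carbon ring expansion of cyclic silyl enol ethers). The base is kept limiting so that the new α′-hydrogen at the ring fusion is not exposed to it.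

Step 14
Reactants: 20 2-bromo enone
Product: 21 enone tert-butyl ester
Conditions: BrZnCH2CO2t-Bu (2 equiv), Pd(P(t-Bu)3)2 (5 mol %), THF, rt
Reagents that add atoms: (2-tert-butoxy-2-oxoethyl)zinc bromide, CC(C)(C)OC(=O)C[Zn]Br
Why: Negishi-type coupling of an alkenyl bromide with a Reformatsky reagent; the α-bromo enone adds readily to the zerovalent palladium complex, and the zinc ester enolate is mild enough at room temperature to leave both ketones and both esters alone.

Step 15
Reactants: 21 enone tert-butyl ester
Product: 22 tertiary allylic alcohol
Conditions: MeLi (1.5 equiv), CeCl3 (anhydrous, 1.6 equiv), THF, −78 °C; aq. NH4Cl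
Reagents that add atoms: methyllithium, [Li]C
Why: 1,2-Addition of the organocerium reagent MeCeCl2, which is nucleophilic but weakly basic and so adds to the hindered enone carbonyl instead of deprotonating the CH2 next to the ester; the ring D ketone lies between two fully substituted carbons and the esters do not react at −78 °C. The configuration of the new carbinol is irrelevant (drawn with its methyl anti to the angular methyl).

Step 16
Reactants: 22 tertiary allylic alcohol
Product: 23 diene lactone
Conditions: CF3CO2H (10 equiv), CH2Cl2, 0 °C → rt; aq. NaHCO3 work-up
Reagents that add atoms: none
Why: Acid ionises the doubly allylic tertiary alcohol to a pentadienyl cation, which loses the ring proton at position 5 to give the 2,3/4,5-diene; protonation of the isopropenyl terminus then gives a tertiary allyl cation that is captured by the carboxyl group set free from the tert-butyl ester (six-membered lactone), and the trimethylsilyl ether is lost. Of the lactones the cations can form, the δ-lactone is the one whose C–O bond re-ionises least readily, so it should accumulate; the exocyclic methylene is deactivated toward protonation by the two flanking carbonyl-bearing quaternary carbons.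

Step 17
Reactants: 23 diene lactone
Product: 24 target (CNP0605450.1)
Conditions: VO(acac)2 (5 mol %), t-BuOOH (1.5 equiv), CH2Cl2, 0 °C → rt
Reagents that add atoms: tert-butyl hydroperoxide, CC(C)(C)OO
Why: Hydroxyl-directed epoxidation; the vanadate ester of the tertiary alcohol faces the exocyclic methylene across ring D (a boat, forced by the endo methyl), so oxygen enters syn to the hydroxyl, which is also the face away from the axial angular methyl. The tetra- and trisubstituted alkenes of the diene have no hydroxyl in reach and are not oxidised by this catalyst system, whereas a peracid would attack them first.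

## Compound list

1 | (S)-(−)-limonene, (4S)-1-methyl-4-(prop-1-en-2-yl)cyclohex-1-ene | CC1=CC[C@@H](C(C)=C)CC1 | starting material
2 | (R)-isopiperitenone, (6R)-3-methyl-6-(prop-1-en-2-yl)cyclohex-2-en-1-one | CC1=CC(=O)[C@@H](C(C)=C)CC1 | intermediate
3 | Meldrum's acid, 2,2-dimethyl-1,3-dioxane-4,6-dione | CC1(C)OC(=O)CC(=O)O1 | starting material
4 | methacryloyl chloride | CC(=C)C(Cl)=O | starting material
5 | acyl Meldrum's acid, 5-(1-hydroxy-2-methylprop-2-en-1-ylidene)-2,2-dimethyl-1,3-dioxane-4,6-dione | CC(=C)C(O)=C1C(=O)OC(C)(C)OC1=O | intermediate (not isolated)
6 | methyl 4-methyl-3-oxopent-4-enoate | COC(=O)CC(=O)C(C)=C | intermediate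
7 | methyl (2Z)-3-[(tert-butyldimethylsilyl)oxy]-4-methylpenta-2,4-dienoate | COC(=O)/C=C(\O[Si](C)(C)C(C)(C)C)C(C)=C | intermediate
8 | cis-fused Diels–Alder adduct: methyl 2-[(tert-butyldimethylsilyl)oxy]-3,8a-dimethyl-5-oxo-6-(prop-1-en-2-yl)-1,4,4a,5,6,7,8,8a-octahydronaphthalene-1-carboxylate; 4a-H and 8a-CH3 cis, both new ring bonds anti to the isopropenyl group, ester endo | COC(=O)[C@@H]1C(O[Si](C)(C)C(C)(C)C)=C(C)C[C@@H]2C(=O)[C@@H](C(C)=C)CC[C@]12C | intermediate
9 | trans-fused diketo ester: methyl 3,8a-dimethyl-2,5-dioxo-6-(prop-1-en-2-yl)decahydronaphthalene-1-carboxylate; 4a-H and 8a-CH3 trans; ester, 3-methyl and isopropenyl equatorial | COC(=O)[C@H]1C(=O)[C@@H](C)C[C@H]2C(=O)[C@@H](C(C)=C)CC[C@]12C | intermediate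
10 | ketal β-keto ester: the 5,5-ethylenedioxy derivative (dioxolane at C5) of 9 | COC(=O)[C@H]1C(=O)[C@@H](C)C[C@H]2C3(OCCO3)[C@@H](C(C)=C)CC[C@]12C | intermediate
11 | methacrolein, 2-methylprop-2-enal | C=C(C)C=O | starting material
12 | keto aldehyde: 10 carrying at C1 an axial 2-methyl-3-oxopropyl chain, anti to the angular methyl | COC(=O)[C@@]1(C[C@@H](C)C=O)C(=O)[C@@H](C)C[C@H]2C3(OCCO3)[C@@H](C(C)=C)CC[C@]12C | intermediate (not isolated)
13 | ketal aldol: bicyclo[3.3.1]nonan-9-one with bridgeheads CO2CH3 and CH3, ring D bridge CH2–CH(CH3)–CH(OH) (methyl and hydroxyl equatorial), ring C trans-fused to the ketalised isopropenylcyclohexane | COC(=O)[C@]12C[C@@H](C)[C@H](O)[C@](C)(C[C@H]3C4(OCCO4)[C@@H](C(C)=C)CC[C@@]31C)C2=O | intermediate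
14 | methylene alcohol: 13 with the bridge C=O replaced by C=CH2 | COC(=O)[C@]12C[C@@H](C)[C@H](O)[C@](C)(C[C@H]3C4(OCCO4)[C@@H](C(C)=C)CC[C@@]31C)C2=C | intermediate
15 | methylene ketone: 14 with the ring D carbinol oxidised to C=O | COC(=O)[C@]12C[C@@H](C)C(=O)[C@](C)(C[C@H]3C4(OCCO4)[C@@H](C(C)=C)CC[C@@]31C)C2=C | intermediate
16 | ketol: 15 with a hydroxyl on the methyl-bearing α-carbon of ring D (OH exo, CH3 endo) | COC(=O)[C@]12C[C@@](C)(O)C(=O)[C@](C)(C[C@H]3C4(OCCO4)[C@@H](C(C)=C)CC[C@@]31C)C2=C | intermediate
17 | diketone: 16 with the dioxolane replaced by C=O | COC(=O)[C@]12C[C@@](C)(O)C(=O)[C@](C)(C[C@H]3C(=O)[C@@H](C(C)=C)CC[C@@]31C)C2=C | intermediate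
18 | bis-silyl compound: trimethylsilyl ether of the tertiary alcohol and trimethylsilyl dienol ether C(OSiMe3)=C(isopropenyl) of the terpene-ring ketone of 17 | COC(=O)[C@]12C[C@@](C)(O[Si](C)(C)C)C(=O)[C@](C)(C[C@H]3C(O[Si](C)(C)C)=C(C(C)=C)CC[C@@]31C)C2=C | intermediate
19 | dibromocyclopropane: CBr2 bridging the two enol ether carbons of 18 on the face anti to the angular methyl | COC(=O)[C@]12C[C@@](C)(O[Si](C)(C)C)C(=O)[C@](C)(C[C@H]3[C@]4(O[Si](C)(C)C)C(Br)(Br)[C@]4(C(C)=C)CC[C@@]31C)C2=C | intermediate (not isolated)
20 | 2-bromo enone: ring B seven-membered, C2 ketone, C3 bromide, C3=C4 alkene, isopropenyl on C4; tertiary alcohol as trimethylsilyl ether | COC(=O)[C@]12C[C@@](C)(O[Si](C)(C)C)C(=O)[C@](C)(C[C@H]3C(=O)C(Br)=C(C(C)=C)CC[C@@]31C)C2=C | intermediate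
21 | enone tert-butyl ester: 20 with CH2CO2t-Bu in place of bromine | COC(=O)[C@]12C[C@@](C)(O[Si](C)(C)C)C(=O)[C@](C)(C[C@H]3C(=O)C(CC(=O)OC(C)(C)C)=C(C(C)=C)CC[C@@]31C)C2=C | intermediate
22 | tertiary allylic alcohol: 21 with ring B position 2 as C(CH3)(OH) | COC(=O)[C@]12C[C@@](C)(O[Si](C)(C)C)C(=O)[C@](C)(C[C@H]3[C@@](C)(O)C(CC(=O)OC(C)(C)C)=C(C(C)=C)CC[C@@]31C)C2=C | intermediate
23 | diene lactone: the target skeleton with C=CH2 on the bridge carbon in place of the epoxide, free tertiary alcohol | COC(=O)[C@]12C[C@@](C)(O)C(=O)[C@](C)(C[C@H]3C(C)=C4CC(=O)OC(C)(C)C4=CC[C@@]31C)C2=C | intermediate
24 | CNP0605450.1 | COC(=O)[C@]12C[C@@](C)(O)C(=O)[C@](C)(C[C@H]3C(C)=C4CC(=O)OC(C)(C)C4=CC[C@@]31C)[C@]21CO1 | target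

## Step count and least certain steps

Total: 17 steps. Longest linear sequence: 16 steps (steps 2–17, from 3 and 4); 15 steps from 1.

**Step 7 (key step).** The second stage is the weak point. Anhydrous acid can open the crowded dioxolane and hand its glycol to the aldehyde, or let the ketal carbon form an enol ether toward the ring-fusion carbon, while the desired enolisation of the hindered ring ketone is slow. The conjugate addition must also join two adjacent quaternary carbons.
Fallback: take the ketal out of the annulation. Diketo ester 9 is treated with 11 under the same two-stage conditions (DBU, then anhydrous TsOH) to give, through the unketalised keto aldehyde F1, the bicyclic aldol with free terpene ketone F2. F2 is then ketalised with (Me3SiOCH2)2 and Me3SiOTf, with K2CO3/MeOH work-up to remove any silyl ether on the carbinol. The reagent can now find only the terpene ketone, because the bridge ketone lies between two quaternary carbons. The sequence returns to the route at 13.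

**Step 4.** The diene might add to the enone face that carries the isopropenyl group, or the hindered pair might react sluggishly. A reversed facial preference would, after step 5, lead into the enantiomeric series.
Fallback: change the terpene antipode. (R)-(+)-Limonene F3 is oxidised as in step 1 to (S)-isopiperitenone F4, which with 7 under the step 4 conditions would give the syn adduct F5 (new bonds on the isopropenyl face). Under the step 5 conditions both α-carbons of the terpene ketone equilibrate (the isopropenyl-bearing carbon quickly, the ring fusion more slowly), and the sequence returns to the route at 9.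

**Step 5.** Migration of the isopropenyl double bond into conjugation with the ketone (via the more acidic hydrogen on the isopropenyl-bearing carbon) may outrun epimerisation of the hindered ring-fusion hydrogen, or the epimerisation may stop short.
Fallback: let both equilibria run to completion with excess NaOMe at rt to give the trans-fused isopropylidene enone F6, then return the double bond by deconjugation. F6 is treated with KOt-Bu (3 equiv) in t-BuOH/THF to form the extended dienolate, which is added to cold aqueous AcOH. Kinetic protonation at the α-carbon restores the isopropenyl ketone; brief contact with Et3N settles the isopropenyl group equatorial. The sequence returns to the route at 9.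

**Step 6.** Site selectivity between the two ketones may be poor (dioxolane at the β-keto ester carbonyl, or at both), because both carbonyls are flanked by substituted carbons and the preference rests on electronic deactivation alone.
Fallback: mask the β-keto ester first. Compound 9 with t-BuMe2SiOTf/Et3N gives the silyl enol ether F7, since only the β-keto ester is acidic enough. Ketalisation of the one remaining ketone under the step 6 conditions gives F8, and Bu4NF/AcOH in THF removes the silyl group. The sequence returns to the route at 10.

**Step 16.** In the cationic manifold, proton loss toward the ring-fusion carbon or the methyl group would give positional isomers of the diene and could epimerise the ring fusion, and capture of the pentadienyl cation by the carboxyl group would give γ-lactones. The acid also meets the free tertiary alcohol next to the exocyclic methylene.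
Fallback: reverse the order in which the methyl group and the lactone are made. Enone ester 21 is treated with Tf2O and 2,6-di-tert-butyl-4-methylpyridine; γ-deprotonation of the O-triflated enone gives the dienyl triflate F9, with the diene already in place. CF3CO2H then cleaves the tert-butyl ester and silyl ether and protonates only the isopropenyl terminus, since protonation of the ring CH would place charge on the triflate-bearing carbon; this closes the triflate lactone F10. Methylation with MeZnCl and Pd(PPh3)4 (a zerovalent palladium complex) in THF returns to the route at 23.

## Further compounds

F1 | step 7 | unketalised keto aldehyde (Michael adduct of 9 and 11) | COC(=O)[C@@]1(C[C@@H](C)C=O)C(=O)[C@@H](C)C[C@H]2C(=O)[C@@H](C(C)=C)CC[C@]12C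
F2 | step 7 | bicyclic aldol with free terpene ketone | COC(=O)[C@]12C[C@@H](C)[C@H](O)[C@](C)(C[C@H]3C(=O)[C@@H](C(C)=C)CC[C@@]31C)C2=O
F3 | step 4 | (R)-(+)-limonene | CC1=CC[C@H](C(C)=C)CC1
F4 | step 4 | (S)-isopiperitenone | CC1=CC(=O)[C@H](C(C)=C)CC1
F5 | step 4 | syn Diels–Alder adduct (epimer of 8 at the isopropenyl-bearing carbon) | COC(=O)[C@@H]1C(O[Si](C)(C)C(C)(C)C)=C(C)C[C@@H]2C(=O)[C@H](C(C)=C)CC[C@]12C
F6 | step 5 | trans-fused isopropylidene enone | COC(=O)[C@H]1C(=O)[C@@H](C)C[C@H]2C(=O)C(=C(C)C)CC[C@]12C
F7 | step 6 | tert-butyldimethylsilyl enol ether of the β-keto ester of 9 | COC(=O)C1=C(O[Si](C)(C)C(C)(C)C)[C@@H](C)C[C@H]2C(=O)[C@@H](C(C)=C)CC[C@]12C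
F8 | step 6 | dioxolane of F7 | COC(=O)C1=C(O[Si](C)(C)C(C)(C)C)[C@@H](C)C[C@H]2C3(OCCO3)[C@@H](C(C)=C)CC[C@]12C
F9 | step 16 | dienyl triflate | COC(=O)[C@]12C[C@@](C)(O[Si](C)(C)C)C(=O)[C@](C)(C[C@H]3C(OS(=O)(=O)C(F)(F)F)=C(CC(=O)OC(C)(C)C)C(C(C)=C)=CC[C@@]31C)C2=C
F10 | step 16 | triflate lactone | COC(=O)[C@]12C[C@@](C)(O)C(=O)[C@](C)(C[C@H]3C(OS(=O)(=O)C(F)(F)F)=C4CC(=O)OC(C)(C)C4=CC[C@@]31C)C2=C
A1 | alternative 1 | metathesis substrate (allyl group on the angular carbon, 2-substituted vinyl ketone side chain on the ring-fusion carbon) | COC(=O)[C@]12C[C@@](C)(O)C(=O)[C@](C)(C[C@@H]([C@H](C)C(=O)C(=C)C(C)(C)O[Si](CC)(CC)CC)[C@@]1(CC=C)C)C2=C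
A2 | alternative 1 | tetracyclic cyclohept-2-enone with triethylsilyl-protected carbinol | COC(=O)[C@]12C[C@@](C)(O)C(=O)[C@](C)(C[C@H]3[C@H](C)C(=O)C(C(C)(C)O[Si](CC)(CC)CC)=CC[C@@]31C)C2=C
A3 | alternative 2 | cis-fused silyl enol ether Diels–Alder adduct (identical with 8) | COC(=O)[C@@H]1C(O[Si](C)(C)C(C)(C)C)=C(C)C[C@@H]2C(=O)[C@@H](C(C)=C)CC[C@]12C
A4 | alternative 3 | tetracyclic 2-bromocyclohept-2-enone (identical with 20) | COC(=O)[C@]12C[C@@](C)(O[Si](C)(C)C)C(=O)[C@](C)(C[C@H]3C(=O)C(Br)=C(C(C)=C)CC[C@@]31C)C2=C
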